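**Retrosynthetic overview**
- Feature: in ring B of the methyl ether half, the ketone carbon sits on C1 between the C2 methoxy group and the C6 methyl group, with oxygen again at C4. This OMe/acyl/alkyl triad on three neighbouring ring atoms is what a 3,5-dioxygenated benzyne leaves after inserting into the CO–CH2 bond of an aroylacetate (C1–CO and C6–CH2 are made together, and CH2CO2Me is later trimmed to CH3).
- Central CH2: cut between C3 of the two rings A. In the forward direction a C3 Mannich base of the methyl ether half releases an ortho-quinone methide, which C3 of ring A of the other half captures while all ring B oxygens are still benzylated. One hydrogenolysis ends the route.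
- Both halves come from one ring A β-keto ester, made from 2,4,6-trihydroxyacetophenone and dimethyl carbonate. Ring A is masked as its bis-MOM ether so that it can be freed without touching the benzyl ethers. Two silyl triflates deliver 5-benzyloxy-3-methoxybenzyne and 3,5-bis(benzyloxy)benzyne.
- The unsymmetrical silyl triflate is made without regiochemical doubt: 5-methoxyresorcinol is brominated first, the retro-Brook shift then singles out the oxygen next to bromine for triflation, and the remote oxygen is benzylated last.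
- Rings: none is built, since all four benzene rings are bought. The only ring closed on the way is the four-membered ring of the insertion, which opens again.

Key step: step 8

Assumption: ring A is the 2,6-dihydroxy-4-methoxyphenyl ring and ring B the methyl-bearing ring of each half; the target has no stereocentre; 3,5-bis(benzyloxy)phenol is taken as purchasable.

Step 1
Reactants: 1 2,4,6-trihydroxyacetophenone
Product: 2 1-(2,6-dihydroxy-4-methoxyphenyl)ethan-1-one
Conditions: Me2SO4 (1.0 equiv), K2CO3 (1.0 equiv), acetone, reflux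
Reagents that add atoms: dimethyl sulfate, COS(=O)(=O)OC
Why: Williamson-type O-methylation, in which the C4 hydroxyl (para to the acetyl group, most acidic, least hindered) should take the single equivalent while the C2 and C6 hydroxyls flank the acetyl group and share its hydrogen bond.

Step 2
Reactants: 2 1-(2,6-dihydroxy-4-methoxyphenyl)ethan-1-one
Product: 3 1-[4-methoxy-2,6-bis(methoxymethoxy)phenyl]ethan-1-one
Conditions: NaH (2.4 equiv), MOMCl (2.4 equiv), DMF, 0 °C to rt
Reagents that add atoms: chloromethyl methyl ether, COCCl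
Why: O-alkylation of the preformed bis(phenoxide), which overcomes the hydrogen bonding of the ortho hydroxyls and installs slim, base-stable acetals that can later be removed beside benzyl ethers.

Step 3
Reactants: 3 1-[4-methoxy-2,6-bis(methoxymethoxy)phenyl]ethan-1-one; 4 dimethyl carbonate
Product: 5 methyl 3-[4-methoxy-2,6-bis(methoxymethoxy)phenyl]-3-oxopropanoate
Conditions: NaH, 4 (excess), THF, reflux; AcOH quench
Reagents that add atoms: none
Why: crossed Claisen condensation of the methyl ketone enolate with a non-enolisable carbonate, driven by deprotonation of the β-keto ester and well known for 2,4,6-trialkoxyacetophenones.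

Step 4
Reactants: 6 5-methoxyresorcinol
Product: 7 4-bromo-5-methoxybenzene-1,3-diol
Conditions: NBS (1.0 equiv), MeCN, −20 °C to 0 °C
Reagents that add atoms: N-bromosuccinimide, O=C1CCC(=O)N1Br
Why: electrophilic aromatic bromination, in which NBS in polar MeCN attacks para to a free hydroxyl; both such positions (C4 and C6, equivalent) lie between OH and OMe, whereas C2 between the two hydroxyls is the site resorcinols brominate least readily.

Step 5
Reactants: 7 4-bromo-5-methoxybenzene-1,3-diol
Product: 8 [(4-bromo-5-methoxy-1,3-phenylene)bis(oxy)]bis(trimethylsilane)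
Conditions: HMDS, THF, 70 °C; concentrate
Reagents that add atoms: hexamethyldisilazane, C[Si](C)(C)N[Si](C)(C)C
Why: O-silylation of both phenols, driven by loss of ammonia, should leave a neutral bis(silyl ether) fit for halogen–metal exchange.

Step 6
Reactants: 8 [(4-bromo-5-methoxy-1,3-phenylene)bis(oxy)]bis(trimethylsilane)
Product: 12 5-hydroxy-3-methoxy-2-(trimethylsilyl)phenyl trifluoromethanesulfonate, via aryllithium 9 (not isolated), via lithium silylphenoxide 10 (not isolated), via O-silylated triflate 11 (not isolated)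
Conditions: n-BuLi (1.05 equiv), THF, −78 °C; Tf2O, −78 °C; then MeOH, citric acid (cat.), 0 °C to rt
Reagents that add atoms: trifluoromethanesulfonic anhydride, O=S(=O)(OS(=O)(=O)C(F)(F)F)C(F)(F)F
Why: bromine–lithium exchange and retro-Brook (1,3 O-to-C) silyl shift can draw only on the silyloxy group ortho to the lithiated carbon, so Tf2O captures the phenoxide next to the new C–Si bond, and mild methanolysis then frees the remote phenol from its labile aryl silyl ether.

Step 7
Reactants: 12 5-hydroxy-3-methoxy-2-(trimethylsilyl)phenyl trifluoromethanesulfonate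
Product: 13 5-(benzyloxy)-3-methoxy-2-(trimethylsilyl)phenyl trifluoromethanesulfonate
Conditions: BnOH, PPh3, DIAD, THF, 0 °C to rt
Reagents that add atoms: benzyl alcohol, OCc1ccccc1
Why: Mitsunobu etherification alkylates the phenol under neutral conditions and so avoids the base or fluoride that would set off loss of the silyl and triflate groups.

Step 8
Reactants: 5 methyl 3-[4-methoxy-2,6-bis(methoxymethoxy)phenyl]-3-oxopropanoate; 13 5-(benzyloxy)-3-methoxy-2-(trimethylsilyl)phenyl trifluoromethanesulfonate
Product: 16 methyl 2-{5-(benzyloxy)-3-methoxy-2-[4-methoxy-2,6-bis(methoxymethoxy)benzoyl]phenyl}acetate, via 5-(benzyloxy)-3-methoxybenzyne 14 (not isolated), via cesium benzocyclobutenoxide 15 (not isolated)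
Conditions: 13 (1.3 equiv), CsF (2.5 equiv), dry MeCN, 80 °C
Reagents that add atoms: none
Why: CsF strips the silyl group of 13 and expels triflate to give aryne 14, and the cesium enolate of 5 adds through carbon to the aryne carbon meta to the methoxy group, because the inductively withdrawing C3 oxygen distorts the triple bond so that this distal carbon is the more electrophilic one and the negative charge develops next to oxygen. The aryl anion so formed closes by 4-exo-trig attack on the ketone to benzocyclobutenoxide 15, and strain-driven fragmentation of the old CO–CH bond places ring B C1 on the ketone carbon and C6 on CH2CO2Me. This is the aryne acyl-alkylation of β-keto esters, known for aroylacetates and for 3,5-dialkoxybenzynes. No ring survives, since the four-membered ring opens again, and the two transient stereocentres of 15 vanish, so no stereocontrol is needed. The step needs regioselective enolate addition, which the 3-methoxy group secures (the 5-benzyloxy group is too remote to compete), and ring closure ahead of protonation of the aryl anion, which the intramolecular reach, the slim MOM groups and the dry medium favour.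

Step 9
Reactants: 16 methyl 2-{5-(benzyloxy)-3-methoxy-2-[4-methoxy-2,6-bis(methoxymethoxy)benzoyl]phenyl}acetate
Product: 17 2-{5-(benzyloxy)-3-methoxy-2-[4-methoxy-2,6-bis(methoxymethoxy)benzoyl]phenyl}acetic acid
Conditions: LiOH, THF–MeOH–H2O, rt; 1 M HCl to pH 4, 0 °C
Reagents that add atoms: lithium hydroxide, [Li+].[OH-]
Why: saponification of the unhindered arylacetic ester, while the diaryl ketone has no α-hydrogen and is shielded by four ortho substituents.

Step 10
Reactants: 17 2-{5-(benzyloxy)-3-methoxy-2-[4-methoxy-2,6-bis(methoxymethoxy)benzoyl]phenyl}acetic acid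
Product: 19 [4-(benzyloxy)-2-methoxy-6-methylphenyl][4-methoxy-2,6-bis(methoxymethoxy)phenyl]methanone, via thiohydroxamate ester 18 (not isolated)
Conditions: 1-hydroxypyridine-2(1H)-thione, DCC, DMAP (cat.), CH2Cl2, 0 °C to rt, dark; then t-BuSH (excess), tungsten lamp, rt
Reagents that add atoms: none
Why: Barton reductive decarboxylation, chosen because an ortho-aroyl arylacetic acid does not lose CO2 on simple heating; the thiohydroxamate ester fragments in a radical chain to CO2 and a benzylic radical, which takes hydrogen from the thiol and leaves the ring B methyl group.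

Step 11
Reactants: 19 [4-(benzyloxy)-2-methoxy-6-methylphenyl][4-methoxy-2,6-bis(methoxymethoxy)phenyl]methanone
Product: 20 [4-(benzyloxy)-2-methoxy-6-methylphenyl](2,6-dihydroxy-4-methoxyphenyl)methanone
Conditions: HCl (aq, cat.), MeOH–THF, 50 °C
Reagents that add atoms: none
Why: acid-catalysed acetal exchange frees only the ring A phenols, leaves benzyl and methyl ethers alone, and lets the large excess of methanol hold the formaldehyde unit as dimethoxymethane so that it cannot bridge the freed ring.

Step 12
Reactants: 21 3,5-bis(benzyloxy)phenol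
Product: 22 3,5-bis(benzyloxy)-2-bromophenol
Conditions: NBS (1.0 equiv), CH2Cl2, −78 °C
Reagents that add atoms: N-bromosuccinimide, O=C1CCC(=O)N1Br
Why: electrophilic bromination, in which NBS in CH2Cl2 at low temperature is delivered ortho to the hydrogen-bonding phenol while the para position is shielded by two benzyloxy groups.

Step 13
Reactants: 22 3,5-bis(benzyloxy)-2-bromophenol
Product: 23 [3,5-bis(benzyloxy)-2-bromophenoxy]trimethylsilane
Conditions: HMDS, THF, 70 °C; concentrate
Reagents that add atoms: hexamethyldisilazane, C[Si](C)(C)N[Si](C)(C)C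
Why: O-silylation of the phenol, driven by loss of ammonia, prepares the silyl donor for the migration.

Step 14
Reactants: 23 [3,5-bis(benzyloxy)-2-bromophenoxy]trimethylsilane
Product: 26 3,5-bis(benzyloxy)-2-(trimethylsilyl)phenyl trifluoromethanesulfonate, via aryllithium 24 (not isolated), via lithium silylphenoxide 25 (not isolated)
Conditions: n-BuLi (1.05 equiv), THF, −78 °C; Tf2O, −78 °C
Reagents that add atoms: trifluoromethanesulfonic anhydride, O=S(=O)(OS(=O)(=O)C(F)(F)F)C(F)(F)F
Why: bromine–lithium exchange (faster at −78 °C than benzylic deprotonation), retro-Brook silyl shift and O-triflation, the standard entry to ortho-silylaryl triflates.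

Step 15
Reactants: 5 methyl 3-[4-methoxy-2,6-bis(methoxymethoxy)phenyl]-3-oxopropanoate; 26 3,5-bis(benzyloxy)-2-(trimethylsilyl)phenyl trifluoromethanesulfonate
Product: 29 methyl 2-{3,5-bis(benzyloxy)-2-[4-methoxy-2,6-bis(methoxymethoxy)benzoyl]phenyl}acetate, via 3,5-bis(benzyloxy)benzyne 27 (not isolated), via cesium benzocyclobutenoxide 28 (not isolated)
Conditions: 26 (1.3 equiv), CsF (2.5 equiv), dry MeCN, 80 °C
Reagents that add atoms: none
Why: the same aryne acyl-alkylation as in step 8, with the 3-benzyloxy group steering the enolate to the distal aryne carbon so that the aroyl group lands between OBn and CH2CO2Me.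

Step 16
Reactants: 29 methyl 2-{3,5-bis(benzyloxy)-2-[4-methoxy-2,6-bis(methoxymethoxy)benzoyl]phenyl}acetate
Product: 30 2-{3,5-bis(benzyloxy)-2-[4-methoxy-2,6-bis(methoxymethoxy)benzoyl]phenyl}acetic acid
Conditions: LiOH, THF–MeOH–H2O, rt; 1 M HCl to pH 4, 0 °C
Reagents that add atoms: lithium hydroxide, [Li+].[OH-]
Why: saponification of the unhindered ester, as in step 9.

Step 17
Reactants: 30 2-{3,5-bis(benzyloxy)-2-[4-methoxy-2,6-bis(methoxymethoxy)benzoyl]phenyl}acetic acid
Product: 32 [2,4-bis(benzyloxy)-6-methylphenyl][4-methoxy-2,6-bis(methoxymethoxy)phenyl]methanone, via thiohydroxamate ester 31 (not isolated)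
Conditions: 1-hydroxypyridine-2(1H)-thione, DCC, DMAP (cat.), CH2Cl2, 0 °C to rt, dark; then t-BuSH (excess), tungsten lamp, rt
Reagents that add atoms: none
Why: Barton reductive decarboxylation, as in step 10, turns CH2CO2H into the ring B methyl group.

Step 18
Reactants: 32 [2,4-bis(benzyloxy)-6-methylphenyl][4-methoxy-2,6-bis(methoxymethoxy)phenyl]methanone
Product: 33 [2,4-bis(benzyloxy)-6-methylphenyl](2,6-dihydroxy-4-methoxyphenyl)methanone
Conditions: HCl (aq, cat.), MeOH–THF, 50 °C
Reagents that add atoms: none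
Why: acid-catalysed MOM acetal exchange, as in step 11, frees ring A only.

Step 19
Reactants: 20 [4-(benzyloxy)-2-methoxy-6-methylphenyl](2,6-dihydroxy-4-methoxyphenyl)methanone
Product: 34 [4-(benzyloxy)-2-methoxy-6-methylphenyl]{3-[(dimethylamino)methyl]-2,6-dihydroxy-4-methoxyphenyl}methanone
Conditions: dimethylmethyleneiminium iodide (1.0 equiv), CH2Cl2, 0 °C to rt; aq NaHCO3
Reagents that add atoms: dimethylmethyleneiminium iodide, C=[N+](C)C.[I-]
Why: Mannich aminomethylation with a preformed iminium salt, in which only the free phloroglucinol ring A reacts (C3 and C5 are equivalent, ring B carries no phenol) and the single equivalent limits double substitution.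

Step 20
Reactants: 34 [4-(benzyloxy)-2-methoxy-6-methylphenyl]{3-[(dimethylamino)methyl]-2,6-dihydroxy-4-methoxyphenyl}methanone; 33 [2,4-bis(benzyloxy)-6-methylphenyl](2,6-dihydroxy-4-methoxyphenyl)methanone
Product: 36 {3-[3-(2,4-bis(benzyloxy)-6-methylbenzoyl)-2,4-dihydroxy-6-methoxybenzyl]-2,6-dihydroxy-4-methoxyphenyl}[4-(benzyloxy)-2-methoxy-6-methylphenyl]methanone, via ortho-quinone methide 35 (not isolated)
Conditions: 33 (1.5 equiv), toluene, 110 °C, N2 sweep
Reagents that add atoms: none
Why: thermal loss of dimethylamine from the ortho-hydroxybenzylamine gives quinone methide 35, and Friedel–Crafts-type conjugate addition of C3 of the free ring A of 33 forms the diarylmethane; this is a known way to unsymmetrical methylene-bridged acylphloroglucinols, and the etherified rings B are far poorer nucleophiles.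

Step 21
Reactants: 36 {3-[3-(2,4-bis(benzyloxy)-6-methylbenzoyl)-2,4-dihydroxy-6-methoxybenzyl]-2,6-dihydroxy-4-methoxyphenyl}[4-(benzyloxy)-2-methoxy-6-methylphenyl]methanone
Product: 37 {3-[3-(2,4-dihydroxy-6-methylbenzoyl)-2,4-dihydroxy-6-methoxybenzyl]-2,6-dihydroxy-4-methoxyphenyl}(4-hydroxy-2-methoxy-6-methylphenyl)methanone (CNP0596095.0)
Conditions: H2 (1 atm), Pd/C, EtOAc–MeOH, rt
Reagents that add atoms: none
Why: neutral hydrogenolysis of the three aryl benzyl ethers, under which the diarylmethane C–C bonds, the methyl ethers and the hindered, hydrogen-bonded diaryl ketones should stay intact.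

**Compound list**
1 | 2,4,6-trihydroxyacetophenone | CC(=O)c1c(O)cc(O)cc1O | starting material
2 | 1-(2,6-dihydroxy-4-methoxyphenyl)ethan-1-one | CC(=O)c1c(O)cc(OC)cc1O | intermediate
3 | 1-[4-methoxy-2,6-bis(methoxymethoxy)phenyl]ethan-1-one | CC(=O)c1c(OCOC)cc(OC)cc1OCOC | intermediate
4 | dimethyl carbonate | COC(=O)OC | starting material
5 | methyl 3-[4-methoxy-2,6-bis(methoxymethoxy)phenyl]-3-oxopropanoate | COC(=O)CC(=O)c1c(OCOC)cc(OC)cc1OCOC | intermediate
6 | 5-methoxyresorcinol | COc1cc(O)cc(O)c1 | starting material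
7 | 4-bromo-5-methoxybenzene-1,3-diol | COc1cc(O)cc(O)c1Br | intermediate
8 | [(4-bromo-5-methoxy-1,3-phenylene)bis(oxy)]bis(trimethylsilane) | COc1cc(O[Si](C)(C)C)cc(O[Si](C)(C)C)c1Br | intermediate
9 | [2-methoxy-4,6-bis(trimethylsilyloxy)phenyl]lithium (not isolated) | COc1cc(O[Si](C)(C)C)cc(O[Si](C)(C)C)c1[Li] | intermediate
10 | lithium 3-methoxy-2-(trimethylsilyl)-5-(trimethylsilyloxy)phenoxide (not isolated) | COc1cc(O[Si](C)(C)C)cc([O-])c1[Si](C)(C)C.[Li+] | intermediate
11 | 3-methoxy-2-(trimethylsilyl)-5-(trimethylsilyloxy)phenyl trifluoromethanesulfonate (not isolated) | COc1cc(O[Si](C)(C)C)cc(OS(=O)(=O)C(F)(F)F)c1[Si](C)(C)C | intermediate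
12 | 5-hydroxy-3-methoxy-2-(trimethylsilyl)phenyl trifluoromethanesulfonate | COc1cc(O)cc(OS(=O)(=O)C(F)(F)F)c1[Si](C)(C)C | intermediate
13 | 5-(benzyloxy)-3-methoxy-2-(trimethylsilyl)phenyl trifluoromethanesulfonate | COc1cc(OCc2ccccc2)cc(OS(=O)(=O)C(F)(F)F)c1[Si](C)(C)C | intermediate
14 | 5-(benzyloxy)-3-methoxybenzyne (not isolated) | COC1=CC(OCc2ccccc2)=CC#C1 | intermediate
15 | cesium alkoxide of methyl 4-(benzyloxy)-8-hydroxy-2-methoxy-8-[4-methoxy-2,6-bis(methoxymethoxy)phenyl]bicyclo[4.2.0]octa-1,3,5-triene-7-carboxylate (not isolated; racemic, both stereocentres lost on fragmentation) | COC(=O)C1c2cc(OCc3ccccc3)cc(OC)c2C1([O-])c1c(OCOC)cc(OC)cc1OCOC.[Cs+] | intermediate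
16 | methyl 2-{5-(benzyloxy)-3-methoxy-2-[4-methoxy-2,6-bis(methoxymethoxy)benzoyl]phenyl}acetate | COC(=O)Cc1cc(OCc2ccccc2)cc(OC)c1C(=O)c1c(OCOC)cc(OC)cc1OCOC | intermediate
17 | 2-{5-(benzyloxy)-3-methoxy-2-[4-methoxy-2,6-bis(methoxymethoxy)benzoyl]phenyl}acetic acid | OC(=O)Cc1cc(OCc2ccccc2)cc(OC)c1C(=O)c1c(OCOC)cc(OC)cc1OCOC | intermediate
18 | 2-thioxopyridin-1(2H)-yl ester of 17 (not isolated) | S=c1ccccn1OC(=O)Cc1cc(OCc2ccccc2)cc(OC)c1C(=O)c1c(OCOC)cc(OC)cc1OCOC | intermediate
19 | [4-(benzyloxy)-2-methoxy-6-methylphenyl][4-methoxy-2,6-bis(methoxymethoxy)phenyl]methanone | Cc1cc(OCc2ccccc2)cc(OC)c1C(=O)c1c(OCOC)cc(OC)cc1OCOC | intermediate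
20 | [4-(benzyloxy)-2-methoxy-6-methylphenyl](2,6-dihydroxy-4-methoxyphenyl)methanone | Cc1cc(OCc2ccccc2)cc(OC)c1C(=O)c1c(O)cc(OC)cc1O | intermediate
21 | 3,5-bis(benzyloxy)phenol | Oc1cc(OCc2ccccc2)cc(OCc2ccccc2)c1 | starting material
22 | 3,5-bis(benzyloxy)-2-bromophenol | Oc1cc(OCc2ccccc2)cc(OCc2ccccc2)c1Br | intermediate
23 | [3,5-bis(benzyloxy)-2-bromophenoxy]trimethylsilane | C[Si](C)(C)Oc1cc(OCc2ccccc2)cc(OCc2ccccc2)c1Br | intermediate
24 | [2,4-bis(benzyloxy)-6-(trimethylsilyloxy)phenyl]lithium (not isolated) | C[Si](C)(C)Oc1cc(OCc2ccccc2)cc(OCc2ccccc2)c1[Li] | intermediate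
25 | lithium 3,5-bis(benzyloxy)-2-(trimethylsilyl)phenoxide (not isolated) | [O-]c1cc(OCc2ccccc2)cc(OCc2ccccc2)c1[Si](C)(C)C.[Li+] | intermediate
26 | 3,5-bis(benzyloxy)-2-(trimethylsilyl)phenyl trifluoromethanesulfonate | C[Si](C)(C)c1c(OCc2ccccc2)cc(OCc2ccccc2)cc1OS(=O)(=O)C(F)(F)F | intermediate
27 | 3,5-bis(benzyloxy)benzyne (not isolated) | c1ccccc1COC1=CC(OCc2ccccc2)=CC#C1 | intermediate
28 | cesium alkoxide of methyl 2,4-bis(benzyloxy)-8-hydroxy-8-[4-methoxy-2,6-bis(methoxymethoxy)phenyl]bicyclo[4.2.0]octa-1,3,5-triene-7-carboxylate (not isolated; racemic, both stereocentres lost on fragmentation) | COC(=O)C1c2cc(OCc3ccccc3)cc(OCc3ccccc3)c2C1([O-])c1c(OCOC)cc(OC)cc1OCOC.[Cs+] | intermediate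
29 | methyl 2-{3,5-bis(benzyloxy)-2-[4-methoxy-2,6-bis(methoxymethoxy)benzoyl]phenyl}acetate | COC(=O)Cc1cc(OCc2ccccc2)cc(OCc2ccccc2)c1C(=O)c1c(OCOC)cc(OC)cc1OCOC | intermediate
30 | 2-{3,5-bis(benzyloxy)-2-[4-methoxy-2,6-bis(methoxymethoxy)benzoyl]phenyl}acetic acid | OC(=O)Cc1cc(OCc2ccccc2)cc(OCc2ccccc2)c1C(=O)c1c(OCOC)cc(OC)cc1OCOC | intermediate
31 | 2-thioxopyridin-1(2H)-yl ester of 30 (not isolated) | S=c1ccccn1OC(=O)Cc1cc(OCc2ccccc2)cc(OCc2ccccc2)c1C(=O)c1c(OCOC)cc(OC)cc1OCOC | intermediate
32 | [2,4-bis(benzyloxy)-6-methylphenyl][4-methoxy-2,6-bis(methoxymethoxy)phenyl]methanone | Cc1cc(OCc2ccccc2)cc(OCc2ccccc2)c1C(=O)c1c(OCOC)cc(OC)cc1OCOC | intermediate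
33 | [2,4-bis(benzyloxy)-6-methylphenyl](2,6-dihydroxy-4-methoxyphenyl)methanone | Cc1cc(OCc2ccccc2)cc(OCc2ccccc2)c1C(=O)c1c(O)cc(OC)cc1O | intermediate
34 | [4-(benzyloxy)-2-methoxy-6-methylphenyl]{3-[(dimethylamino)methyl]-2,6-dihydroxy-4-methoxyphenyl}methanone | Cc1cc(OCc2ccccc2)cc(OC)c1C(=O)c1c(O)cc(OC)c(CN(C)C)c1O | intermediate
35 | 2-[4-(benzyloxy)-2-methoxy-6-methylbenzoyl]-3-hydroxy-5-methoxy-6-methylidenecyclohexa-2,4-dien-1-one (not isolated) | C=C1C(OC)=CC(O)=C(C(=O)c2c(C)cc(OCc3ccccc3)cc2OC)C1=O | intermediate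
36 | {3-[3-(2,4-bis(benzyloxy)-6-methylbenzoyl)-2,4-dihydroxy-6-methoxybenzyl]-2,6-dihydroxy-4-methoxyphenyl}[4-(benzyloxy)-2-methoxy-6-methylphenyl]methanone | COc1cc(O)c(C(=O)c2c(C)cc(OCc3ccccc3)cc2OCc2ccccc2)c(O)c1Cc1c(OC)cc(O)c(C(=O)c2c(C)cc(OCc3ccccc3)cc2OC)c1O | intermediate
37 | {3-[3-(2,4-dihydroxy-6-methylbenzoyl)-2,4-dihydroxy-6-methoxybenzyl]-2,6-dihydroxy-4-methoxyphenyl}(4-hydroxy-2-methoxy-6-methylphenyl)methanone (CNP0596095.0) | COc1cc(O)c(C(=O)c2c(C)cc(O)cc2O)c(O)c1Cc1c(OC)cc(O)c(C(=O)c2c(C)cc(O)cc2OC)c1O | target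

**Step count**
Total steps: 21.
Longest linear sequence: 11 steps (6 → 7 → 8 → 12 → 13 → 16 → 17 → 19 → 20 → 34 → 36 → 37).

**Steps most likely to fail**

1. Step 8 (step 15 runs the same risk). The aryl anion may be protonated before it closes onto the hindered, electron-rich ketone, which would stop the sequence at plain α-arylation. The product enolate may also be arylated again by surplus aryne.
Fallback, from 6, back at 19, by aryllithium addition to an aldehyde and oxidation. Compound 6 would be converted with NaH and MOMCl in DMF into 1-methoxy-3,5-bis(methoxymethoxy)benzene F1. n-BuLi (THF, 0 °C) should lithiate F1 between the two chelating MOM groups to give [4-methoxy-2,6-bis(methoxymethoxy)phenyl]lithium F2. Purchased 2,4-dihydroxy-6-methylbenzaldehyde F3 would be benzylated at its non-chelated C4 hydroxyl (BnBr, one equivalent, K2CO3, acetone) to 4-(benzyloxy)-2-hydroxy-6-methylbenzaldehyde F4. Methylation (MeI, K2CO3, DMF) would then give 4-(benzyloxy)-2-methoxy-6-methylbenzaldehyde F5. Addition of F2 to F5 at −78 °C should give racemic [4-(benzyloxy)-2-methoxy-6-methylphenyl][4-methoxy-2,6-bis(methoxymethoxy)phenyl]methanol F6. Dess–Martin oxidation of F6 erases the carbinol centre and delivers 19, so steps 8 to 10 are bypassed.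
For the other half, exhaustive benzylation of F3 would give 2,4-bis(benzyloxy)-6-methylbenzaldehyde F7. Addition of F2 to F7 would give racemic [2,4-bis(benzyloxy)-6-methylphenyl][4-methoxy-2,6-bis(methoxymethoxy)phenyl]methanol F8, and the same oxidation would lead to 32.

2. Step 20. Reversible quinone methide formation, promoted by the liberated amine at the temperature needed, may redistribute the methylene bridge between the two halves. The free C5 positions may also carry the reaction on to oligomers.
Fallback, from 20 and 33, back at 36, without a preformed electrophile. Equimolar 20 and 33 would be condensed directly with aqueous formaldehyde (half an equivalent per phenol) and NaOH in MeOH–THF at rt. This is Lederer–Manasse hydroxymethylation followed by capture of the quinone methide in situ, the classical way to methylene-bis(acylphloroglucinols). Compound 36 would then form beside two symmetrical dimers, bis{3-[4-(benzyloxy)-2-methoxy-6-methylbenzoyl]-2,4-dihydroxy-6-methoxyphenyl}methane F9 and bis{3-[2,4-bis(benzyloxy)-6-methylbenzoyl]-2,4-dihydroxy-6-methoxyphenyl}methane F10. Since the three differ stepwise by one benzyl group, they should separate on silica.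

3. Step 10 (and its twin, step 17). The stabilised benzylic radical takes hydrogen from the thiol slowly, so recombination with the thiopyridyl group may compete. Activation of the acid may also be diverted by cyclisation onto the neighbouring ketone oxygen.
Fallback, from 17, back at 19, by direct single-electron oxidation of the carboxylate without any activated ester. Compound 17 would be irradiated with blue LEDs in 1,2-dichloroethane in the presence of 9-mesityl-10-methylacridinium perchlorate (cat.), diphenyl disulfide (cat.) and 2,6-lutidine. This is a photoredox hydrodecarboxylation known for arylacetic acids, in which the thiophenol formed in situ is the better hydrogen donor towards benzylic radicals. The detour makes no compound outside the list (F0), and it would serve 30 to 32 in the same way.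

**Further compounds**
F1 | step 8 | 1-methoxy-3,5-bis(methoxymethoxy)benzene | COCOc1cc(OC)cc(OCOC)c1
F2 | step 8 | [4-methoxy-2,6-bis(methoxymethoxy)phenyl]lithium | [Li]c1c(OCOC)cc(OC)cc1OCOC
F3 | step 8 | 2,4-dihydroxy-6-methylbenzaldehyde (purchased) | Cc1cc(O)cc(O)c1C=O
F4 | step 8 | 4-(benzyloxy)-2-hydroxy-6-methylbenzaldehyde | Cc1cc(OCc2ccccc2)cc(O)c1C=O
F5 | step 8 | 4-(benzyloxy)-2-methoxy-6-methylbenzaldehyde | Cc1cc(OCc2ccccc2)cc(OC)c1C=O
F6 | step 8 | [4-(benzyloxy)-2-methoxy-6-methylphenyl][4-methoxy-2,6-bis(methoxymethoxy)phenyl]methanol (racemic) | Cc1cc(OCc2ccccc2)cc(OC)c1C(O)c1c(OCOC)cc(OC)cc1OCOC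
F7 | step 8 | 2,4-bis(benzyloxy)-6-methylbenzaldehyde | Cc1cc(OCc2ccccc2)cc(OCc2ccccc2)c1C=O
F8 | step 8 | [2,4-bis(benzyloxy)-6-methylphenyl][4-methoxy-2,6-bis(methoxymethoxy)phenyl]methanol (racemic) | Cc1cc(OCc2ccccc2)cc(OCc2ccccc2)c1C(O)c1c(OCOC)cc(OC)cc1OCOC
F9 | step 20 | bis{3-[4-(benzyloxy)-2-methoxy-6-methylbenzoyl]-2,4-dihydroxy-6-methoxyphenyl}methane | COc1cc(O)c(C(=O)c2c(C)cc(OCc3ccccc3)cc2OC)c(O)c1Cc1c(OC)cc(O)c(C(=O)c2c(C)cc(OCc3ccccc3)cc2OC)c1O
F10 | step 20 | bis{3-[2,4-bis(benzyloxy)-6-methylbenzoyl]-2,4-dihydroxy-6-methoxyphenyl}methane | COc1cc(O)c(C(=O)c2c(C)cc(OCc3ccccc3)cc2OCc2ccccc2)c(O)c1Cc1c(OC)cc(O)c(C(=O)c2c(C)cc(OCc3ccccc3)cc2OCc2ccccc2)c1O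
F0 | step 10 | none | none
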